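The runs were generated by integration on assumed constants, noise included.

I began with the easy step of counting turnovers. A first product has taken one partner, a bis adduct two and a triple product three, so the turnover count is first plus twice bis plus three times triple, as a fraction of the starting material charged. The first product itself is what the other readings leave of the charge.

| flask | starting material | partner | remark | time |
|---|---|---|---|---|
| zeta | 20 mM | 0.74 equiv | run made earlier |  |
| alpha | 20 mM | 1.8 equiv | run made earlier |  |
| alder | 20 mM | 0.800 equiv |  | 1.0 h |
| oak | 20 mM | 0.500 equiv |  | 1.0 h |
| elm | 20 mM | 1.20 equiv |  | 1.0 h |

| run | time / min | bis adduct / % | triple product / % | starting material / % |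
|---|---|---|---|---|
| zeta | 2.00 | 6 | 0 | 83 |
| zeta | 6.00 | 8 | 0 | 68 |
| zeta | 10.0 | 11 | 0 | 64 |
| zeta | 15.0 | 14 | 0 | 60 |
| zeta | 25.0 | 19 | 0 | 56 |
| zeta | 30.0 | 24 | 0 | 53 |
| alpha | 2.50 | 14 | 3 | 57 |
| alpha | 4.00 | 22 | 6 | 49 |
| alpha | 6.00 | 26 | 7 | 42 |
| alpha | 10.0 | 36 | 5 | 35 |
| alpha | 20.0 | 52 | 3 | 25 |
| alpha | 30.0 | 57 | 5 | 19 |

(each reading ± 1.5 percentage points)

1. which of these holds the largest part of the starting material at the end of alder (bis adduct / starting material / triple product / first product)
2. which of these holds the largest part of the starting material at the end of oak (bis adduct / starting material / triple product / first product)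
3. which of these holds the largest part of the starting material at the end of elm (bis adduct / starting material / triple product / first product)
4. how much bis adduct is there at the end of elm, in percent of the starting material charged

- the numbers in the tables scatter by 1.5 percentage points (one standard deviation)

At the last zeta reading that left 23.0% of first product and a count of 0.710 against 0.74 equiv charged, so 95.9% of the partner had been taken while 53% of the starting material stood: partner was the limiting reagent in zeta.

Next I needed the way a count divides. Writing c for the fraction of starting material consumed, I took bis plus triple over c squared as the second-addition index. The last readings give 1.09 in zeta and 0.945 in alpha, and I carried their mean, 1.02, as a reading. Counting triple as bis, the count is then c plus the index times c squared.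

For elm with its whole charge taken, this gave c = 70.1% and bis 49.9%. The weak link was that whole charge, so I reforged it with the zeta share, though that share is no firmer than readings scattering by 1.5 percentage points. The count became 1.15, c became 68.1%, and I committed to bis 47.1% in elm, above starting material 31.9% and first product 21.0%. The same reckoning gave c = 50.7% in alder, which kept starting material ahead at 49.3% against bis 26.1%. In oak it gave c = 35.3%, with starting material again ahead at 64.7% against bis 12.7%. The reading to watch in elm was therefore the starting material, which the index turns into bis.

The forecast named starting material for alder, starting material for oak and bis adduct for elm, “so bis is largest, though not by much”, with bis at 41% where mine stood higher.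

Elm gave 46.1% of bis adduct.

    starting material + partner → first product (k = 10.0 M⁻¹ min⁻¹)
    partner + first product → bis adduct (k = 20.0 M⁻¹ min⁻¹)
    partner + bis adduct ⇌ triple product (K = 35.0 M⁻¹, k = 13.0 M⁻¹ min⁻¹)
    partner ⇌ dormant form (K = 1.60, k = 0.180 min⁻¹)

At 1.00 h elm held 1.14% of its partner free and 2.82% of that charge as dormant form. Its starting material of 31.8% gives, through the index, bis plus triple of 47.3%, and elm held 46.5%. The neighbour flask with 2.00 equiv of partner, otherwise as elm, ended with starting material 8.87%, for which the index gives 84.4%, and it held 83.0%.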